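A ratio of 12.2 to one is what I read at 40.0 h from the west and south-east runs, pooled. It sets side product against intermediate A, intermediate B and target together, and I call it the branch ratio, a selectivity factor. The west readings at that time sum to 100%, so I count each species as one unit of starting material.

the same everywhere: starting material 0.050 M
- west: second reagent 2 equiv; third reagent 0.90 equiv; solid reagent 0.65 equiv; run made earlier
- south-east: second reagent 2 equiv; third reagent 0.90 equiv; solid reagent 2.6 equiv; run made earlier
- south: second reagent 3 equiv; third reagent 0.90 equiv; solid reagent 1.3 equiv; run made earlier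
- zeta: second reagent 2.00 equiv; third reagent 0.900 equiv; solid reagent 1.30 equiv; time 30 h
- beta: second reagent 2.00 equiv; third reagent 0.900 equiv; solid reagent 1.30 equiv; time 50 h

| run | time / h | intermediate B / % | target / % | side product / % | intermediate A / % | starting material / % |
|---|---|---|---|---|---|---|
| west | 6.00 | 0.2 | 0.2 | 31.2 | 1.7 | 68.1 |
| west | 12.0 | 0.3 | 0 | 49.1 | 3.1 | 47.1 |
| west | 20.0 | 1.0 | 0 | 64.7 | 4.2 | 31.1 |
| west | 25.0 | 0.9 | 0.4 | 69.8 | 4.6 | 24.6 |
| west | 30.0 | 1.6 | 0 | 74.4 | 4.8 | 19.3 |
| west | 40.0 | 1.8 | 0.7 | 80.6 | 4.9 | 12.0 |
| south-east | 3.00 | 0 | 0 | 17.8 | 0.9 | 81.4 |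
| south-east | 5.00 | 0 | 0.3 | 25.8 | 2.1 | 70.7 |
| south-east | 8.00 | 0.1 | 0.1 | 38.2 | 2.4 | 60.4 |
| south-east | 12.0 | 0.5 | 0 | 49.2 | 2.6 | 47.8 |
| south-east | 20.0 | 1.0 | 0 | 64.4 | 3.6 | 31.8 |
| south-east | 40.0 | 2.1 | 0 | 81.0 | 3.8 | 13.1 |
| south | 8.00 | 0 | 0 | 51.6 | 1.3 | 47.9 |
| south | 15.0 | 0 | 0.4 | 70.6 | 2.3 | 25.5 |
| south | 20.0 | 1.2 | 0 | 79.1 | 2.2 | 16.7 |
| south | 30.0 | 0.8 | 0.2 | 87.9 | 3.2 | 7.7 |
| south | 40.0 | 2.6 | 0 | 92.4 | 1.6 | 5.0 |

(readings scatter by 0.5 percentage points)

1. which of these there is most of at the end, counted by the starting material in it, zeta (intermediate B / starting material / side product / intermediate A)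
2. which of these there is most of at the end, counted by the starting material in it, beta (intermediate B / starting material / side product / intermediate A)
3. the largest of these amounts at the end, in percent of the starting material charged, zeta
4. the largest of these amounts at the end, in percent of the starting material charged, beta

- given per volume of solution although it is solid: solid reagent
- at the start none of the solid reagent is in solution

I order the clocks from fast to slow. The solid comes first: from 0.65 equiv to 2.6 equiv, starting material at 40.0 h reads 12.0% against 13.1%, so the solid shows no clock of its own here. Next is starting material: west keeps 19.3% at 30.0 h, a log slope of 0.0548 h⁻¹ and a half-life of 12.6 h. Then intermediate A levels off, reading 4.8% and then 4.9% in west. Target is last, and its highest west reading is 0.7%, against a scatter of 0.5 percentage points.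

The south readings at 40.0 h give a branch ratio of 22.0, higher than at the lower charge. So in these readings the ratio rises with second reagent.

Side product is what has left, times br/(1+br). For zeta I take the west reading of starting material and get 74.6%. For beta, the late west slope of 0.0475 h⁻¹ leaves 7.46% of starting material, so side product is 85.5%.

The forecast, a little below mine, names side product at 74.3% (72.5% to 76%) for zeta and side product at 84.5% (82.5% to 86.5%) for beta, and says of the solid “it probably stays saturated”.

The flasks give side product at 74.7% in zeta and side product at 84.9% in beta. Side product in beta stands 10 points above zeta, and the difference in time is the main reason for that gap.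

    starting material + partner → intermediate A (k = 1.00 M⁻¹ h⁻¹)
    second reagent + intermediate A → intermediate B (k = 0.280 M⁻¹ h⁻¹)
    third reagent + intermediate B → target (k = 0.250 M⁻¹ h⁻¹)
    starting material + second reagent → side product (k = 0.670 M⁻¹ h⁻¹)
    solid reagent ⇌ partner, rate k5*(cs5 - [partner]) while solid is left; crystals form when [partner] > cs5 (solubility = 4.80 mM, k = 0.610 h⁻¹)
    partner → decomposition product (k = 3.80 × 10⁻⁵ h⁻¹)

Zeta's branch ratio is 12.9: second reagent competes with a partner that stands at 0.00472 M. The partner's low solubility is part of the reason: without it, zeta's side product is 49.4%, not 74.7%. A neighbour of zeta with 0.013 M of starting material, equivalents held, keeps its partner at 0.00474 M. Its second reagent is diluted, so I scale the ratio to 3.16. That flask gives 3.60, with side product at 35.4%.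

The numbers in the tables were generated by integration from invented constants; scatter was added.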